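## Retrosynthetic overview

1. Last bond: C7–C8 (sp2–sp3, next to ring A). Alkenyl iodide 25 is joined to racemic γ-chloroethyl pyrone 7 by a nickel-catalysed enantioconvergent reductive coupling. The pyrone γ-carbon is a nucleophile everywhere else in the route; here it is used as its electrophilic (enolonium-type) chloride, and the ligand sets C8.
2. C2–C3: vinylogous aldol of the ring B dienolate (from 22) with aldehyde 17 (anti, Felkin) sets C2 and C3.
3. Aldehyde 17 comes from a titanium syn-aldol on (E)-3-iodo-2-methylpropenal (C4, C5). The east arm 22 comes from a vinylogous aldol of pyrone 5 with propanal, then lipase resolution (C2′, C3′).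
4. Rings: both γ-pyrone rings are the same building block 5, formed once at the start (step 1). Ring B is elaborated on both ethyl groups, ring A on one. No ring is formed later.

Numbering used below: the nonenyl chain between the rings is C2–C9 counted from ring B (C2 on ring B, C8 on ring A); the pentanyl arm is C2′, C3′.

Assumption: auxiliary propionate 12, the bis(oxazoline) ligand, the lipase and the unnumbered reagents are bought; pyrone 5 is made rather than bought.

## Route

Step 1
Reactants: 1 pentan-3-one; 2 propanoic acid (2.5 equiv)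
Product: 5 2,6-diethyl-3,5-dimethyl-4H-pyran-4-one, via diketone 3 (not isolated), via triketone 4 (not isolated)
Conditions: polyphosphoric acid, 95 °C, 6 h
Reagents that add atoms: none
Why: Polyphosphoric acid turns the acid into a mixed anhydride that C-acylates both α-carbons of the ketone (3, then 4), and the 1,3,5-triketone cyclodehydrates to the aromatic γ-pyrone (classical polyphosphoric acid pyrone synthesis); no stereocentre.

Step 2
Reactants: 5 2,6-diethyl-3,5-dimethyl-4H-pyran-4-one
Product: 7 rac-2-(1-chloroethyl)-6-ethyl-3,5-dimethyl-4H-pyran-4-one, via sodium dienolate 6 (not isolated)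
Conditions: NaN(SiMe3)2 (1.05 equiv), THF, −78 °C; cannulated into N-chlorosuccinimide (1.2 equiv), THF, −78 °C; aq. NH4Cl
Reagents that add atoms: N-chlorosuccinimide, O=C1CCC(=O)N1Cl
Why: γ-Deprotonation gives the sodium dienolate 6, which is more reactive toward N–Cl donors than a lithium dienolate and is chlorinated at its exocyclic γ-carbon because that restores the aromatic pyrone (electrophilic halogenation of a vinylogous enolate, inverse addition limiting dichlorination); the new centre is left racemic because both enantiomers converge in step 12.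

Step 3
Reactants: 8 prop-2-yn-1-ol
Product: 10 (2E)-3-iodo-2-methylprop-2-en-1-ol, via alkenylalane 9 (not isolated)
Conditions: AlMe3 (3 equiv), Cp2ZrCl2 (0.25 equiv), CH2Cl2, 0 °C to rt; then iodine, THF, −30 to 0 °C; aq. K2CO3
Reagents that add atoms: trimethylaluminium, C[Al](C)C; iodine, II
Why: Negishi zirconium-catalysed carboalumination adds methyl and aluminium syn across the alkyne with aluminium on the terminal carbon, and iododealumination goes with retention, which fixes the E trisubstituted alkene of the target.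

Step 4
Reactants: 10 (2E)-3-iodo-2-methylprop-2-en-1-ol
Product: 11 (2E)-3-iodo-2-methylprop-2-enal
Conditions: MnO2 (15 equiv), CH2Cl2, rt; filtered and used as a solution
Reagents that add atoms: none
Why: Heterogeneous MnO2 oxidises the allylic alcohol selectively to the enal (allylic oxidation) without touching the alkenyl iodide or the alkene geometry.

Step 5
Reactants: 12 1-[(4R)-4-benzyl-2-thioxo-1,3-thiazolidin-3-yl]propan-1-one; 11 (2E)-3-iodo-2-methylprop-2-enal
Product: 14 (2R,3R,4E)-1-[(4R)-4-benzyl-2-thioxo-1,3-thiazolidin-3-yl]-3-hydroxy-5-iodo-2,4-dimethylpent-4-en-1-one, via titanium enolate 13 (not isolated)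
Conditions: TiCl4 (1.05 equiv), i-Pr2NEt (1.1 equiv), N-methylpyrrolidinone (1.0 equiv), CH2Cl2, 0 °C; then 11, 0 °C; aq. NH4Cl
Reagents that add atoms: none
Why: Crimmins titanium aldol: the Z chlorotitanium enolate 13 reacts through the non-chelated Zimmerman–Traxler chair on the face away from the benzyl group, giving the Evans-syn adduct and setting the two new centres R,R (C4 and C5 of the target chain).

Step 6
Reactants: 14 syn aldol adduct
Product: 15 (2R,3R,4E)-1-[(4R)-4-benzyl-2-thioxo-1,3-thiazolidin-3-yl]-3-[(tert-butyldimethylsilyl)oxy]-5-iodo-2,4-dimethylpent-4-en-1-one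
Conditions: TBSOTf (1.3 equiv), 2,6-lutidine (2 equiv), CH2Cl2, 0 °C
Reagents that add atoms: tert-butyldimethylsilyl trifluoromethanesulfonate, CC(C)(C)[Si](C)(C)OS(=O)(=O)C(F)(F)F
Why: Silyl ether formation on the secondary alcohol blocks retro-aldol and β-elimination and gives a bulky, non-chelating β-substituent for the Felkin-controlled step 10; no stereocentre is touched.

Step 7
Reactants: 15 silyl ether
Product: 17 (2R,3R,4E)-3-[(tert-butyldimethylsilyl)oxy]-5-iodo-2,4-dimethylpent-4-enal, via aluminium hemiaminal 16 (not isolated)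
Conditions: i-Bu2AlH (2 equiv), CH2Cl2, −78 °C; aq. KNaC4H4O6; used at once
Reagents that add atoms: none
Why: Partial reduction of an N-acylthiazolidinethione: hydride adds once to the activated carbonyl and the aluminium hemiaminal 16 collapses only on work-up, so the aldehyde is released without over-reduction or α-epimerisation.

Step 8
Reactants: 5 2,6-diethyl-3,5-dimethyl-4H-pyran-4-one; 18 propanal
Product: 21 (2RS,3RS)-2-(6-ethyl-3,5-dimethyl-4-oxo-4H-pyran-2-yl)pentan-3-yl acetate (racemic anti), via lithium dienolate 19 (not isolated), via lithium aldolate 20 (not isolated)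
Conditions: LiN(SiMe3)2 (1.05 equiv), THF, −78 °C; 18 (1.5 equiv), −78 °C; Ac2O (3 equiv), −78 to 0 °C; syn isomer removed by chromatography
Reagents that add atoms: acetic anhydride, CC(=O)OC(C)=O
Why: Vinylogous aldol of the lithium pyrone dienolate through an open transition state (lithium sits on the remote ring oxygen and holds the aldolate against retro-aldol) in which the aldehyde ethyl group lies anti to the pyrone ring and the aldehyde hydrogen over the γ-methyl, which gives mainly the anti adduct (about 3–5:1 expected); the aldolate is O-acetylated in the same flask for the resolution.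

Step 9
Reactants: 21 racemic anti acetate
Product: 22 2-ethyl-6-[(2R,3R)-3-hydroxypentan-2-yl]-3,5-dimethyl-4H-pyran-4-one
Conditions: immobilised Candida antarctica lipase B, pH 7 phosphate buffer/MTBE, 30 °C, stopped near 48% conversion; chromatography
Reagents that add atoms: none
Why: Lipase kinetic resolution by enantioselective ester hydrolysis: by the Kazlauskas rule the ester whose carbinol carbon is R (large CH(Me)pyranyl, medium ethyl) is hydrolysed faster, so 22 is released in high ee while the (2S,3S)-acetate stays esterified and is separated (maximum yield 50%).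

Step 10
Reactants: 22 (2R,3R)-alcohol (1.2 equiv); 17 aldehyde (1.0 equiv)
Product: 24 2-[(2S,3S,4S,5R,6E)-5-[(tert-butyldimethylsilyl)oxy]-3-hydroxy-7-iodo-4,6-dimethylhept-6-en-2-yl]-6-[(2R,3R)-3-hydroxypentan-2-yl]-3,5-dimethyl-4H-pyran-4-one, via dilithio dienolate 23 (not isolated)
Conditions: LiN(SiMe3)2 (2.45 equiv), THF, −78 °C, 45 min; 17, −78 °C, 1 h; aq. NH4Cl at −78 °C; chromatography
Reagents that add atoms: none
Why: Vinylogous aldol with Felkin–Anh control: the first equivalent of base makes the alkoxide, which steers the second deprotonation to the distant ethyl group, and the dienolate adds with the same anti preference as in step 8 and anti to the CH(OTBS) branch of the α-methyl aldehyde, setting C2 (S) and C3 (S) as the anti, 3,4-syn isomer.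

Step 11
Reactants: 24 silyl ether diol
Product: 25 2-[(2S,3S,4S,5R,6E)-3,5-dihydroxy-7-iodo-4,6-dimethylhept-6-en-2-yl]-6-[(2R,3R)-3-hydroxypentan-2-yl]-3,5-dimethyl-4H-pyran-4-one
Conditions: HF·pyridine, pyridine, THF, 0 °C to rt
Reagents that add atoms: none
Why: Buffered fluoride desilylation cleaves the Si–O bond without ionising the allylic alcohol or epimerising the pyrone-bearing centres.

Step 12
Reactants: 25 alkenyl iodide triol (1.0 equiv); 7 rac-2-(1-chloroethyl)-6-ethyl-3,5-dimethyl-4H-pyran-4-one (2.0 equiv)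
Product: 26 2-[(2S,3S,4S,5R,6E,8S)-8-(6-ethyl-3,5-dimethyl-4-oxo-4H-pyran-2-yl)-3,5-dihydroxy-4,6-dimethylnon-6-en-2-yl]-6-[(2R,3R)-3-hydroxypentan-2-yl]-3,5-dimethyl-4H-pyran-4-one (target)
Conditions: NiCl2·glyme (10 mol %), (3aR,3a′R,8aS,8a′S)-2,2′-(cyclopropane-1,1-diyl)bis(3a,8a-dihydro-8H-indeno[1,2-d]oxazole) (11 mol %; antipode confirmed on the model pair 7 + 10 so that C8 is S), Mn powder (3 equiv), N,N-dimethylacetamide, 0 °C; preparative HPLC
Reagents that add atoms: none
Why: Proposed new method: chloride 7 is the polarity-reversed (vinylogous enolonium) form of the pyrone γ-carbon, and chlorine abstraction by low-valent nickel gives a planar γ-pyronyl radical (a vinylogous α-keto radical), so both enantiomers of 7 converge, while the chiral bis(oxazoline) alkenylnickel species formed from the E iodide captures this radical and reductively eliminates with retention of alkene geometry, the ligand setting C8 as S; the closest known reaction type is the nickel-catalysed enantioconvergent reductive cross-coupling of 1-chloroethylarenes with alkenyl bromides, which tolerates free hydroxyl groups.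

## Compound list

1 | pentan-3-one | CCC(=O)CC | starting material
2 | propanoic acid | CCC(=O)O | starting material
3 | 4-methylheptane-3,5-dione (stereo/enol mixture, not isolated) | CCC(=O)C(C)C(=O)CC | intermediate
4 | 4,6-dimethylnonane-3,5,7-trione (stereo/enol mixture, not isolated) | CCC(=O)C(C)C(=O)C(C)C(=O)CC | intermediate
5 | 2,6-diethyl-3,5-dimethyl-4H-pyran-4-one | CCc1oc(CC)c(C)c(=O)c1C | intermediate
6 | sodium (2Z)-6-ethyl-2-ethylidene-3,5-dimethyl-2H-pyran-4-olate (not isolated) | C/C=C1\OC(CC)=C(C)C(O[Na])=C1C | intermediate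
7 | rac-2-(1-chloroethyl)-6-ethyl-3,5-dimethyl-4H-pyran-4-one | CCc1oc(C(C)Cl)c(C)c(=O)c1C | intermediate
8 | prop-2-yn-1-ol | C#CCO | starting material
9 | dimethylaluminium (2E)-3-(dimethylalumanyl)-2-methylprop-2-en-1-olate (not isolated) | C[Al](C)/C=C(\C)CO[Al](C)C | intermediate
10 | (2E)-3-iodo-2-methylprop-2-en-1-ol | OC/C(C)=C/I | intermediate
11 | (2E)-3-iodo-2-methylprop-2-enal | O=C/C(C)=C/I | intermediate
12 | 1-[(4R)-4-benzyl-2-thioxo-1,3-thiazolidin-3-yl]propan-1-one | CCC(=O)N1[C@H](Cc2ccccc2)CSC1=S | starting material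
13 | trichlorotitanium (Z)-enolate of 12 (not isolated) | C/C=C(\O[Ti](Cl)(Cl)Cl)N1[C@H](Cc2ccccc2)CSC1=S | intermediate
14 | (2R,3R,4E)-1-[(4R)-4-benzyl-2-thioxo-1,3-thiazolidin-3-yl]-3-hydroxy-5-iodo-2,4-dimethylpent-4-en-1-one | O=C([C@H](C)[C@@H](O)/C(C)=C/I)N1[C@H](Cc2ccccc2)CSC1=S | intermediate
15 | (2R,3R,4E)-1-[(4R)-4-benzyl-2-thioxo-1,3-thiazolidin-3-yl]-3-[(tert-butyldimethylsilyl)oxy]-5-iodo-2,4-dimethylpent-4-en-1-one | O=C([C@H](C)[C@@H](O[Si](C)(C)C(C)(C)C)/C(C)=C/I)N1[C@H](Cc2ccccc2)CSC1=S | intermediate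
16 | diisobutylaluminium hemiaminal of 15 (C1 configuration undefined, not isolated) | CC(C)C[Al](CC(C)C)OC([C@H](C)[C@@H](O[Si](C)(C)C(C)(C)C)/C(C)=C/I)N1[C@H](Cc2ccccc2)CSC1=S | intermediate
17 | (2R,3R,4E)-3-[(tert-butyldimethylsilyl)oxy]-5-iodo-2,4-dimethylpent-4-enal | O=C[C@H](C)[C@@H](O[Si](C)(C)C(C)(C)C)/C(C)=C/I | intermediate
18 | propanal | CCC=O | starting material
19 | lithium (2Z)-6-ethyl-2-ethylidene-3,5-dimethyl-2H-pyran-4-olate (not isolated) | C/C=C1\OC(CC)=C(C)C(O[Li])=C1C | intermediate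
20 | lithium (2RS,3RS)-2-(6-ethyl-3,5-dimethyl-4-oxo-4H-pyran-2-yl)pentan-3-olate (racemate, one enantiomer drawn, not isolated) | CCc1oc([C@H](C)[C@H](O[Li])CC)c(C)c(=O)c1C | intermediate
21 | (2RS,3RS)-2-(6-ethyl-3,5-dimethyl-4-oxo-4H-pyran-2-yl)pentan-3-yl acetate (racemate, one enantiomer drawn) | CCc1oc([C@H](C)[C@H](OC(C)=O)CC)c(C)c(=O)c1C | intermediate
22 | 2-ethyl-6-[(2R,3R)-3-hydroxypentan-2-yl]-3,5-dimethyl-4H-pyran-4-one | CCc1oc([C@H](C)[C@H](O)CC)c(C)c(=O)c1C | intermediate
23 | dilithium (2Z)-2-ethylidene-3,5-dimethyl-6-[(2R,3R)-3-oxidopentan-2-yl]-2H-pyran-4-olate (not isolated) | C/C=C1\OC([C@H](C)[C@H](O[Li])CC)=C(C)C(O[Li])=C1C | intermediate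
24 | 2-[(2S,3S,4S,5R,6E)-5-[(tert-butyldimethylsilyl)oxy]-3-hydroxy-7-iodo-4,6-dimethylhept-6-en-2-yl]-6-[(2R,3R)-3-hydroxypentan-2-yl]-3,5-dimethyl-4H-pyran-4-one | I/C=C(\C)[C@H](O[Si](C)(C)C(C)(C)C)[C@@H](C)[C@H](O)[C@H](C)c1oc([C@H](C)[C@H](O)CC)c(C)c(=O)c1C | intermediate
25 | 2-[(2S,3S,4S,5R,6E)-3,5-dihydroxy-7-iodo-4,6-dimethylhept-6-en-2-yl]-6-[(2R,3R)-3-hydroxypentan-2-yl]-3,5-dimethyl-4H-pyran-4-one | I/C=C(\C)[C@H](O)[C@@H](C)[C@H](O)[C@H](C)c1oc([C@H](C)[C@H](O)CC)c(C)c(=O)c1C | intermediate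
26 | 2-[(2S,3S,4S,5R,6E,8S)-8-(6-ethyl-3,5-dimethyl-4-oxo-4H-pyran-2-yl)-3,5-dihydroxy-4,6-dimethylnon-6-en-2-yl]-6-[(2R,3R)-3-hydroxypentan-2-yl]-3,5-dimethyl-4H-pyran-4-one | CCc1oc([C@@H](C)/C=C(\C)[C@H](O)[C@@H](C)[C@H](O)[C@H](C)c2oc([C@H](C)[C@H](O)CC)c(C)c(=O)c2C)c(C)c(=O)c1C | target

## Step count and risks

Total step count: 12. Longest linear sequence: 8 steps (8 → 10 → 11 → 14 → 15 → 17 → 24 → 25 → 26; steps 3, 4, 5, 6, 7, 10, 11, 12).

Steps most likely to fail:

**Step 12 (nickel coupling on the complete iodide).** Pyrone γ-chlorides are untested in this coupling; the risks are low conversion, homodimers, or poor control at C8. The fallback sets out from 7 and 10 and comes back at 26. The same polarity-reversed coupling is run first on the simplest alkenyl iodide, where ee is easy to assay and the ligand easy to tune. rac-7 and 10 under the step 12 conditions give the allylic alcohol F1. MnO2 gives the enal F2. Titanium enolate 13 adds to it to give the syn aldol adduct F3. TBSOTf/2,6-lutidine gives the silyl ether F4, and i-Bu2AlH gives the aldehyde F5. F5 is added at −78 °C to dilithio dienolate 23, made without excess amide to spare the C8–H of ring A, giving the 5-O-TBS ether of the target F6. HF·pyridine then gives 26. The route becomes linear and ring A is carried through base, which is why it is not the first choice.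

**Step 10 (anti, Felkin vinylogous aldol).** The open transition state may give a poor ratio at C2/C3. The fallback sets out from 22 and 17 and comes back at 25; it replaces aldol stereocontrol by a directed reduction. TESCl/imidazole on 22 gives the triethylsilyl ether F7. Its lithium dienolate and 17 give the aldol adducts as a C2/C3 mixture F8. Dess–Martin periodinane gives the C3 ketone F9, in which C2 is now labile. HF·pyridine removes both silyl groups to give the keto diol F10. Zn(BH4)2 (Et2O, −20 °C) reduces the chelated β-hydroxy ketone from the face opposite the C4 methyl, giving 3,4-syn and 3,5-syn. The labile C2 centre equilibrates through the enol, and the epimer that is Felkin-matched (hydride anti to the pyrone, C2/C3 anti) is consumed, giving 25.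

**Step 9 (lipase resolution of a hindered acetate).** The enzyme may be slow or poorly selective with a branched large group. The fallback sets out from 21 and comes back at 22; it uses covalent diastereomers instead of an enzyme. K2CO3/MeOH gives the racemic anti alcohol F11. (S)-O-methylmandelic acid, DCC and DMAP give two esters, the (2R,3R) ester F12 and the (2S,3S) ester F13, which are separated by chromatography. K2CO3/MeOH on F12 returns 22.

## Further compounds

F1 | step 12 | 2-ethyl-6-[(2S,3E)-5-hydroxy-4-methylpent-3-en-2-yl]-3,5-dimethyl-4H-pyran-4-one | CCc1oc([C@@H](C)/C=C(\C)CO)c(C)c(=O)c1C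
F2 | step 12 | (2E,4S)-4-(6-ethyl-3,5-dimethyl-4-oxo-4H-pyran-2-yl)-2-methylpent-2-enal | CCc1oc([C@@H](C)/C=C(\C)C=O)c(C)c(=O)c1C
F3 | step 12 | (2R,3R,4E,6S)-1-[(4R)-4-benzyl-2-thioxo-1,3-thiazolidin-3-yl]-6-(6-ethyl-3,5-dimethyl-4-oxo-4H-pyran-2-yl)-3-hydroxy-2,4-dimethylhept-4-en-1-one | O=C([C@H](C)[C@@H](O)/C(C)=C/[C@H](C)c1oc(CC)c(C)c(=O)c1C)N1[C@H](Cc2ccccc2)CSC1=S
F4 | step 12 | (2R,3R,4E,6S)-1-[(4R)-4-benzyl-2-thioxo-1,3-thiazolidin-3-yl]-3-[(tert-butyldimethylsilyl)oxy]-6-(6-ethyl-3,5-dimethyl-4-oxo-4H-pyran-2-yl)-2,4-dimethylhept-4-en-1-one | O=C([C@H](C)[C@@H](O[Si](C)(C)C(C)(C)C)/C(C)=C/[C@H](C)c1oc(CC)c(C)c(=O)c1C)N1[C@H](Cc2ccccc2)CSC1=S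
F5 | step 12 | (2R,3R,4E,6S)-3-[(tert-butyldimethylsilyl)oxy]-6-(6-ethyl-3,5-dimethyl-4-oxo-4H-pyran-2-yl)-2,4-dimethylhept-4-enal | O=C[C@H](C)[C@@H](O[Si](C)(C)C(C)(C)C)/C(C)=C/[C@H](C)c1oc(CC)c(C)c(=O)c1C
F6 | step 12 | 2-[(2S,3S,4S,5R,6E,8S)-5-[(tert-butyldimethylsilyl)oxy]-8-(6-ethyl-3,5-dimethyl-4-oxo-4H-pyran-2-yl)-3-hydroxy-4,6-dimethylnon-6-en-2-yl]-6-[(2R,3R)-3-hydroxypentan-2-yl]-3,5-dimethyl-4H-pyran-4-one | CCc1oc([C@@H](C)/C=C(\C)[C@H](O[Si](C)(C)C(C)(C)C)[C@@H](C)[C@H](O)[C@H](C)c2oc([C@H](C)[C@H](O)CC)c(C)c(=O)c2C)c(C)c(=O)c1C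
F7 | step 10 | 2-ethyl-3,5-dimethyl-6-[(2R,3R)-3-(triethylsilyloxy)pentan-2-yl]-4H-pyran-4-one | CCc1oc([C@H](C)[C@H](O[Si](CC)(CC)CC)CC)c(C)c(=O)c1C
F8 | step 10 | 2-[(4S,5R,6E)-5-[(tert-butyldimethylsilyl)oxy]-3-hydroxy-7-iodo-4,6-dimethylhept-6-en-2-yl]-3,5-dimethyl-6-[(2R,3R)-3-(triethylsilyloxy)pentan-2-yl]-4H-pyran-4-one (mixture at C2 and C3) | I/C=C(\C)[C@H](O[Si](C)(C)C(C)(C)C)[C@@H](C)C(O)C(C)c1oc([C@H](C)[C@H](O[Si](CC)(CC)CC)CC)c(C)c(=O)c1C
F9 | step 10 | 2-[(4R,5R,6E)-5-[(tert-butyldimethylsilyl)oxy]-7-iodo-4,6-dimethyl-3-oxohept-6-en-2-yl]-3,5-dimethyl-6-[(2R,3R)-3-(triethylsilyloxy)pentan-2-yl]-4H-pyran-4-one (C2 labile) | I/C=C(\C)[C@H](O[Si](C)(C)C(C)(C)C)[C@@H](C)C(=O)C(C)c1oc([C@H](C)[C@H](O[Si](CC)(CC)CC)CC)c(C)c(=O)c1C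
F10 | step 10 | 2-[(4R,5R,6E)-5-hydroxy-7-iodo-4,6-dimethyl-3-oxohept-6-en-2-yl]-6-[(2R,3R)-3-hydroxypentan-2-yl]-3,5-dimethyl-4H-pyran-4-one (C2 labile) | I/C=C(\C)[C@H](O)[C@@H](C)C(=O)C(C)c1oc([C@H](C)[C@H](O)CC)c(C)c(=O)c1C
F11 | step 9 | 2-ethyl-6-[(2RS,3RS)-3-hydroxypentan-2-yl]-3,5-dimethyl-4H-pyran-4-one (racemate, one enantiomer drawn) | CCc1oc([C@H](C)[C@H](O)CC)c(C)c(=O)c1C
F12 | step 9 | (2R,3R)-2-(6-ethyl-3,5-dimethyl-4-oxo-4H-pyran-2-yl)pentan-3-yl (2S)-methoxy(phenyl)acetate | CCc1oc([C@H](C)[C@H](OC(=O)[C@@H](OC)c2ccccc2)CC)c(C)c(=O)c1C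
F13 | step 9 | (2S,3S)-2-(6-ethyl-3,5-dimethyl-4-oxo-4H-pyran-2-yl)pentan-3-yl (2S)-methoxy(phenyl)acetate | CCc1oc([C@@H](C)[C@@H](OC(=O)[C@@H](OC)c2ccccc2)CC)c(C)c(=O)c1C
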